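**Retrosynthetic overview**
- One strategic bond: the diaryl ether C–O bond, cut between a catechol oxygen and C1 of the 2,4-dibromophenyl ring. This gives 3,6-dibromocatechol (C2v-symmetric, so either OH gives the same ether) and a (2,4-dibromophenyl)(2,4,6-trimethoxyphenyl)iodonium salt as a metal-free aryl donor that leaves all C–Br bonds alone.
- 3,6-Dibromocatechol ⇒ 1,4-dibromo-2,3-dimethoxybenzene (BBr3) ⇒ veratrole (double directed ortho-lithiation/bromination; electrophilic bromination would give the 4,5-pattern).
- Iodonium salt ⇒ 2,4-dibromo-1-iodobenzene + 1,3,5-trimethoxybenzene (one-pot oxidation and ligand exchange).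
- No ring is formed: both benzene rings are bought intact and joined in the last step.

Assumption: the target has no stereocentre or stereoaxis, so it is made as the single achiral compound; 3,6-dibromocatechol is treated as not cheaply available and is made from veratrole (if it is bought, only steps 3 and 4 remain).

**Step 1**
Reactants: 1 veratrole (1,2-dimethoxybenzene)
Product: 3 1,4-dibromo-2,3-dimethoxybenzene, via 3,6-dilithio-1,2-dimethoxybenzene 2 (not isolated)
Conditions: n-BuLi (2.5 equiv), TMEDA (2.5 equiv), hexane/Et2O, 0 °C → rt, 24 h; then BrCl2C–CCl2Br (2.6 equiv), THF, −78 °C → rt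
Reagents that add atoms: 1,2-dibromo-1,1,2,2-tetrachloroethane, BrC(Cl)(Cl)C(Cl)(Cl)Br
Why: Directed ortho-metalation: each OMe directs n-BuLi/TMEDA to its one free ortho position (C3 and C6), and the dilithio species is brominated by Br+ transfer from the perhaloethane.

**Step 2**
Reactants: 3 1,4-dibromo-2,3-dimethoxybenzene
Product: 5 3,6-dibromobenzene-1,2-diol (3,6-dibromocatechol), via 2,4,7-tribromo-1,3,2-benzodioxaborole 4 (not isolated)
Conditions: BBr3 (2.5 equiv), CH2Cl2, −78 °C → rt; then H2O, 0 °C
Reagents that add atoms: none
Why: BBr3 O-demethylation of aryl methyl ethers (bromide SN2 on the boron-complexed O–CH3); the aryl C–Br bonds are inert and the cyclic bromoborate 4 hydrolyses on work-up.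

**Step 3**
Reactants: 6 2,4-dibromo-1-iodobenzene; 7 1,3,5-trimethoxybenzene
Product: 9 (2,4-dibromophenyl)(2,4,6-trimethoxyphenyl)iodonium 4-methylbenzenesulfonate, via 2,4-dibromo-1-[hydroxy(tosyloxy)iodo]benzene 8 (not isolated)
Conditions: mCPBA (1.05 equiv), TsOH·H2O (1.05 equiv), MeCN, 77 °C, 1 h; then 7 (1.05 equiv), 77 °C → rt; Et2O trituration
Reagents that add atoms: p-toluenesulfonic acid (used as monohydrate), Cc1ccc(cc1)S(=O)(=O)O
Why: One-pot oxidation of the aryl iodide to a Koser-type iodine(III) tosylate, then electrophilic aromatic substitution (ligand exchange) on the very electron-rich trimethoxybenzene, whose three C–H positions are equivalent and which is added only after the peracid is consumed.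

**Step 4**
Reactants: 5 3,6-dibromobenzene-1,2-diol; 9 (2,4-dibromophenyl)(2,4,6-trimethoxyphenyl)iodonium 4-methylbenzenesulfonate
Product: 12 3,6-dibromo-2-(2,4-dibromophenoxy)phenol, via potassium 3,6-dibromo-2-hydroxyphenolate 10 (not isolated), via (3,6-dibromo-2-hydroxyphenoxy)(2,4-dibromophenyl)(2,4,6-trimethoxyphenyl)-λ3-iodane 11 (not isolated)
Conditions: 5 (1.3 equiv), t-BuOK (1.0 equiv), THF, 0 °C, Ar; then 9 (1.0 equiv), 0 → 40 °C, dark; aq NH4Cl
Reagents that add atoms: none
Why: Proposed new method: chemoselective mono-O-arylation of an unprotected catechol by an aryl(trimethoxyphenyl)iodonium salt, not shown for free catechols because iodine(III) reagents normally oxidise them to o-quinones; one equivalent of base gives the hydrogen-bonded monophenoxide 10, which displaces tosylate at iodine to form the T-shaped aryloxy-λ3-iodane 11, and three-centre ligand coupling transfers the electron-poorer ortho-bromo aryl ring to oxygen while the trimethoxyphenyl dummy leaves as its iodide; the two bromines make the catechol harder to oxidise, no base remains to ionise the product (whose OH is also flanked by Br and the new aryloxy group) so a second arylation is held back, and with no transition metal the four C–Br bonds are untouched; the closest known reaction type is the metal-free O-arylation of simple monophenols with diaryliodonium salts.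

**Compound list**
1 | veratrole (1,2-dimethoxybenzene) | COc1ccccc1OC | starting material
2 | 3,6-dilithio-1,2-dimethoxybenzene | COc1c([Li])ccc([Li])c1OC | intermediate
3 | 1,4-dibromo-2,3-dimethoxybenzene | COc1c(Br)ccc(Br)c1OC | intermediate
4 | 2,4,7-tribromo-1,3,2-benzodioxaborole | BrB1Oc2c(Br)ccc(Br)c2O1 | intermediate
5 | 3,6-dibromobenzene-1,2-diol (3,6-dibromocatechol) | Oc1c(Br)ccc(Br)c1O | intermediate
6 | 2,4-dibromo-1-iodobenzene | Ic1ccc(Br)cc1Br | starting material
7 | 1,3,5-trimethoxybenzene | COc1cc(OC)cc(OC)c1 | starting material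
8 | 2,4-dibromo-1-[hydroxy(tosyloxy)iodo]benzene | Cc1ccc(cc1)S(=O)(=O)OI(O)c1ccc(Br)cc1Br | intermediate
9 | (2,4-dibromophenyl)(2,4,6-trimethoxyphenyl)iodonium 4-methylbenzenesulfonate | COc1cc(OC)c([I+]c2ccc(Br)cc2Br)c(OC)c1.Cc1ccc(cc1)S(=O)(=O)[O-] | intermediate
10 | potassium 3,6-dibromo-2-hydroxyphenolate | [K+].[O-]c1c(Br)ccc(Br)c1O | intermediate
11 | (3,6-dibromo-2-hydroxyphenoxy)(2,4-dibromophenyl)(2,4,6-trimethoxyphenyl)-λ3-iodane | COc1cc(OC)c(c(OC)c1)I(Oc1c(O)c(Br)ccc1Br)c1ccc(Br)cc1Br | intermediate
12 | 3,6-dibromo-2-(2,4-dibromophenoxy)phenol (achiral) | Oc1c(Br)ccc(Br)c1Oc1ccc(Br)cc1Br | target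

**Step count**
Total: 4 steps (steps 1–2 and step 3 are two branches joined in step 4). Longest linear sequence: 3 steps (1, 2, 4).

**Steps most likely to fail**

Step 4 (the proposed new step). Risks are electron-transfer oxidation of the catecholate by iodine(III), double arylation, and cyclisation of the product phenoxide onto the ortho-bromine if base is in excess. The fallback uses known chemistry, sets out from 5 and comes back at 12. 5 is mono-methylated (MeI 1.0 equiv, Li2CO3, DMF, 50 °C; over-methylated material is 3 and goes back through step 2) to 3,6-dibromo-2-methoxyphenol F1. F1, now an ordinary monophenol, is O-arylated with 9 (t-BuOK, THF, 40 °C; the established diaryliodonium arylation of phenoxides) to 1,4-dibromo-2-(2,4-dibromophenoxy)-3-methoxybenzene F2. BBr3 (CH2Cl2, −78 °C → rt) cleaves only the methyl ether and gives 12.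

Step 1. The second lithiation can stall on the already anionic ring and give mono/dibromide mixtures. The fallback sets out from 1 and comes back at 5, replacing steps 1 and 2. A single ortho-lithiation of 1 (n-BuLi 1.1 equiv, TMEDA, Et2O, 0 °C → rt) and the same bromine source give 1-bromo-2,3-dimethoxybenzene F3. BBr3 gives 3-bromobenzene-1,2-diol F4. The second bromine is then introduced electrophilically by amine-directed ortho-bromination (t-BuNH2, Br2, toluene, −78 °C), where the hydrogen-bonded N-bromoamine delivers Br to the only free position ortho to an OH (C6), giving 5.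

Step 3. The electron-poor, ortho-bromo aryl iodide may oxidise slowly or incompletely. The fallback sets out from 6 and comes back at 9, and reverses the roles so that 6 never has to be oxidised. I/Mg exchange (i-PrMgCl·LiCl, THF, −40 °C; C–I reacts, C–Br does not), B(OMe)3 and dilute HCl give (2,4-dibromophenyl)boronic acid F5. F5 transfers its aryl group ipso to the iodine of [bis(acetoxy)iodo]-2,4,6-trimethoxybenzene (CF3CH2OH, rt) to give (2,4-dibromophenyl)(2,4,6-trimethoxyphenyl)iodonium acetate F6. TsOH·H2O exchanges the anion to give 9.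

**Further compounds**
F1 | step 4 | 3,6-dibromo-2-methoxyphenol | COc1c(Br)ccc(Br)c1O
F2 | step 4 | 1,4-dibromo-2-(2,4-dibromophenoxy)-3-methoxybenzene | COc1c(Br)ccc(Br)c1Oc1ccc(Br)cc1Br
F3 | step 1 | 1-bromo-2,3-dimethoxybenzene | COc1cccc(Br)c1OC
F4 | step 1 | 3-bromobenzene-1,2-diol | Oc1cccc(Br)c1O
F5 | step 3 | (2,4-dibromophenyl)boronic acid | OB(O)c1ccc(Br)cc1Br
F6 | step 3 | (2,4-dibromophenyl)(2,4,6-trimethoxyphenyl)iodonium acetate | COc1cc(OC)c([I+]c2ccc(Br)cc2Br)c(OC)c1.CC(=O)[O-]
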